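**Plan**

- Retrosynthesis: (a) the three phenolic O–H bonds are masked as methoxymethyl acetals; (b) the C6–C(CH3)2 bond is traced by an aromatic Claisen rearrangement to the O5–CH2 bond of a 5‑O‑prenyl ether; (c) the O1–C8a and C4–C4a bonds of ring C are cut together, leaving a 3,5‑dioxygenated benzyne and an (S)‑3‑aryl‑3‑silyloxypropanoate.
- Enabling feature: O1 and C4 sit on the neighbouring ring A carbons C8a and C4a, and only C4a has an oxygen‑bearing neighbour (C5). Ring A can therefore enter as a 3‑alkoxyaryne with two electronically different ends, and O1–C2–C3–C4 as a four‑atom unit, nucleophilic at O and electrophilic at the ester carbon.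
- Forward: rings A and B are bought (phloroglucinol, acetovanillone) and elaborated in three steps each; ring C closes in step 7. The C4 carbonyl made there is then used twice: to free O5 selectively and to steer the prenyl group from O5 to C6. Global deprotection ends the route.
- Stereochemistry: the only stereocentre, C2 (S), is set by asymmetric transfer hydrogenation of a β‑keto ester (step 6) and carried through the annulation with its C–O bond intact.

Key step: step 7

Remark: the C6 substituent is bound through its quaternary carbon; a [3,3] shift of a 3‑methylbut‑2‑enyl aryl ether delivers exactly this connectivity.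

**Route**

Step 1
Reactants: 1 phloroglucinol (benzene‑1,3,5‑triol)
Product: 2 3,5‑bis(methoxymethoxy)phenol
Conditions: MOMCl (2.0 equiv), i‑Pr2NEt (2.2 equiv), DMF, 0 → 20 °C
Reagents that add atoms: chloromethyl methyl ether, COCCl
Why: Williamson‑type O‑alkylation of a phenol; with two equivalents the symmetric bis‑acetal should be the main product and is separated from the recyclable mono‑ and tris‑ethers.

Step 2
Reactants: 2 3,5‑bis(methoxymethoxy)phenol
Product: 3 2‑bromo‑3,5‑bis(methoxymethoxy)phenol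
Conditions: NBS (1.0 equiv), CH2Cl2, −78 → 0 °C
Reagents that add atoms: N‑bromosuccinimide, O=C1CCC(=O)N1Br
Why: electrophilic aromatic bromination should go ortho to the free hydroxyl (two equivalent, hydrogen‑bond‑assisted ortho sites against one para site flanked by two acetals), as in the usual preparation of 3,5‑dialkoxy aryne precursors.

Step 3
Reactants: 3 2‑bromo‑3,5‑bis(methoxymethoxy)phenol
Product: 6 3,5‑bis(methoxymethoxy)‑2‑(trimethylsilyl)phenyl trifluoromethanesulfonate, via trimethylsilyl ether 4 (not isolated), via lithium phenolate 5 (not isolated)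
Conditions: HMDS, THF, 65 °C, evaporate; n‑BuLi, THF, −78 °C; Tf2O, −78 → 20 °C
Reagents that add atoms: hexamethyldisilazane, C[Si](C)(C)N[Si](C)(C)C; trifluoromethanesulfonic anhydride, O=S(=O)(OS(=O)(=O)C(F)(F)F)C(F)(F)F
Why: O‑silylation, bromine–lithium exchange and a 1,3 O‑to‑C silyl shift (retro‑Brook rearrangement) put silicon on carbon and leave a phenolate that is trapped as the triflate, the standard route to o‑silylaryl triflates.

Step 4
Reactants: 7 acetovanillone (1‑(4‑hydroxy‑3‑methoxyphenyl)ethan‑1‑one)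
Product: 8 1‑[3‑methoxy‑4‑(methoxymethoxy)phenyl]ethan‑1‑one
Conditions: MOMCl, i‑Pr2NEt, CH2Cl2, 0 → 20 °C
Reagents that add atoms: chloromethyl methyl ether, COCCl
Why: Williamson‑type acetalisation of the phenol; the acetal should survive the base, hydride‑transfer and fluoride steps ahead.

Step 5
Reactants: 8 1‑[3‑methoxy‑4‑(methoxymethoxy)phenyl]ethan‑1‑one
Product: 9 methyl 3‑[3‑methoxy‑4‑(methoxymethoxy)phenyl]‑3‑oxopropanoate
Conditions: NaH (2.5 equiv), (MeO)2CO, THF, 65 °C; aq. HCl work‑up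
Reagents that add atoms: dimethyl carbonate, COC(=O)OC
Why: crossed Claisen condensation of the ketone enolate with dimethyl carbonate, driven by deprotonation of the β‑keto ester formed.

Step 6
Reactants: 9 methyl 3‑[3‑methoxy‑4‑(methoxymethoxy)phenyl]‑3‑oxopropanoate
Product: 10 methyl (3S)‑3‑hydroxy‑3‑[3‑methoxy‑4‑(methoxymethoxy)phenyl]propanoate
Conditions: RuCl(p‑cymene)[(S,S)‑TsDPEN] (1 mol %), HCO2H–Et3N (5:2), 40 °C
Reagents that add atoms: none
Why: Noyori–Ikariya asymmetric transfer hydrogenation of an aryl ketone; the (S,S) catalyst should deliver hydride to the Re face (aryl group held over the arene ligand) and so set the (S) carbinol centre that becomes C2.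

Step 7
Reactants: 6 3,5‑bis(methoxymethoxy)‑2‑(trimethylsilyl)phenyl trifluoromethanesulfonate; 10 methyl (3S)‑3‑hydroxy‑3‑[3‑methoxy‑4‑(methoxymethoxy)phenyl]propanoate
Product: 13 (2S)‑5,7‑bis(methoxymethoxy)‑2‑[3‑methoxy‑4‑(methoxymethoxy)phenyl]‑2,3‑dihydro‑4H‑chromen‑4‑one, via trimethylsilyl ether 11 (not isolated), via 3,5‑bis(methoxymethoxy)benzyne 12 (not isolated)
Conditions: HMDS, TMSCl (cat.), THF, 50 °C, evaporate; 6 (1.5 equiv), CsF (4 equiv), 18‑crown‑6 (0.5 equiv), THF, 25 → 60 °C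
Reagents that add atoms: none
Why: Proposed new method: fluoride removes the C‑silyl group of 6, which loses triflate to give aryne 12, and in the same aprotic medium unmasks silyl ether 11 as a caesium alkoxide; the alkoxide adds to the aryne carbon remote from the flanking methoxymethoxy group, the resulting aryl anion attacks the methyl ester and expels methoxide, and the methoxide is taken up as MeOSiMe3 by silyl transfer from 11 or Me3SiF. The closest known reaction types are the annulation of arynes with methyl salicylates to xanthones and the insertion of arynes into the N–C(=O) bond of β‑lactams to 2,3‑dihydroquinolin‑4‑ones; new here is an aliphatic β‑silyloxy ester as the four‑atom partner. Ring C is closed by a 6‑exo‑trig acyl substitution of the aryl anion at the ester carbon, a formal [4+2] of O–C–C–C=O with the aryne C≡C. No stereocentre is formed: C2 comes from 10 and its C–O bond is never broken, so the S configuration should be retained. Regioselectivity is needed and is secured by the oxygen at the future C5, which is next to only one aryne carbon and makes the far carbon the electrophilic one (aryne distortion, inductive stabilisation of the anion beside oxygen). Acylation must also outrun protonation of the aryl anion, which the absence of any O–H or N–H and the six‑membered transition state should secure, and silyl capture of methoxide should keep the medium non‑basic for C2 and the enolisable C3.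

Step 8
Reactants: 13 (2S)‑5,7‑bis(methoxymethoxy)‑2‑[3‑methoxy‑4‑(methoxymethoxy)phenyl]‑2,3‑dihydro‑4H‑chromen‑4‑one
Product: 14 (2S)‑5‑hydroxy‑7‑(methoxymethoxy)‑2‑[3‑methoxy‑4‑(methoxymethoxy)phenyl]‑2,3‑dihydro‑4H‑chromen‑4‑one
Conditions: I2 (10 mol %), MeOH, 20 °C, stopped at mono‑cleavage
Reagents that add atoms: none
Why: acid‑catalysed acetal exchange with methanol; the 5‑O acetal, peri to the C4 carbonyl, should go first because the carbonyl oxygen holds the activating acid at that acetal and the product is a hydrogen‑bonded chelate, the usual order for methoxymethyl ethers ortho to an aryl ketone.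

Step 9
Reactants: 14 (2S)‑5‑hydroxy‑7‑(methoxymethoxy)‑2‑[3‑methoxy‑4‑(methoxymethoxy)phenyl]‑2,3‑dihydro‑4H‑chromen‑4‑one
Product: 15 (2S)‑7‑(methoxymethoxy)‑2‑[3‑methoxy‑4‑(methoxymethoxy)phenyl]‑5‑[(3‑methylbut‑2‑en‑1‑yl)oxy]‑2,3‑dihydro‑4H‑chromen‑4‑one
Conditions: 3‑methylbut‑2‑en‑1‑ol, PPh3, DIAD, THF, 0 → 20 °C
Reagents that add atoms: 3‑methylbut‑2‑en‑1‑ol, CC(C)=CCO
Why: Mitsunobu etherification of the chelated, weakly nucleophilic 5‑OH under near‑neutral conditions, so that no base can open ring C; this is the known way to 5‑O‑prenyl ethers of 7,4'‑protected flavanones.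

Step 10
Reactants: 15 (2S)‑7‑(methoxymethoxy)‑2‑[3‑methoxy‑4‑(methoxymethoxy)phenyl]‑5‑[(3‑methylbut‑2‑en‑1‑yl)oxy]‑2,3‑dihydro‑4H‑chromen‑4‑one
Product: 17 (2S)‑5‑hydroxy‑7‑(methoxymethoxy)‑2‑[3‑methoxy‑4‑(methoxymethoxy)phenyl]‑6‑(2‑methylbut‑3‑en‑2‑yl)‑2,3‑dihydro‑4H‑chromen‑4‑one, via cyclohexadienone 16 (not isolated)
Conditions: Eu(fod)3 (10 mol %; fod = 6,6,7,7,8,8,8‑heptafluoro‑2,2‑dimethyloctane‑3,5‑dionate), CHCl3, 50 °C
Reagents that add atoms: none
Why: lanthanide‑catalysed aromatic Claisen rearrangement ([3,3]) of the O5/C4=O chelate, a reaction known for 5‑O‑prenylflavanones; C6 is the only free ortho position (C4a is a ring‑fusion carbon), the allyl unit arrives inverted as the 2‑methylbut‑3‑en‑2‑yl group, dienone 16 tautomerises to the hydrogen‑bonded phenol, C2 is untouched, and the mild temperature should stop the sequence before a Cope shift to C8.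

Step 11
Reactants: 17 (2S)‑5‑hydroxy‑7‑(methoxymethoxy)‑2‑[3‑methoxy‑4‑(methoxymethoxy)phenyl]‑6‑(2‑methylbut‑3‑en‑2‑yl)‑2,3‑dihydro‑4H‑chromen‑4‑one
Product: 18 (2S)‑5,7‑dihydroxy‑2‑(4‑hydroxy‑3‑methoxyphenyl)‑6‑(2‑methylbut‑3‑en‑2‑yl)‑2,3‑dihydro‑4H‑chromen‑4‑one
Conditions: 3 M HCl (aq), MeOH, 45 °C
Reagents that add atoms: none
Why: acid‑catalysed acetal methanolysis of the two remaining methoxymethyl ethers; the monosubstituted alkene is slow to protonate and flavanones should not racemise under mild acid.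

**Compound list**

1 | phloroglucinol (benzene‑1,3,5‑triol) | Oc1cc(O)cc(O)c1 | starting material
2 | 3,5‑bis(methoxymethoxy)phenol | COCOc1cc(O)cc(OCOC)c1 | intermediate
3 | 2‑bromo‑3,5‑bis(methoxymethoxy)phenol | COCOc1cc(O)c(Br)c(OCOC)c1 | intermediate
4 | [2‑bromo‑3,5‑bis(methoxymethoxy)phenoxy]trimethylsilane | COCOc1cc(O[Si](C)(C)C)c(Br)c(OCOC)c1 | intermediate
5 | lithium 3,5‑bis(methoxymethoxy)‑2‑(trimethylsilyl)phenolate | COCOc1cc([O-])c([Si](C)(C)C)c(OCOC)c1.[Li+] | intermediate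
6 | 3,5‑bis(methoxymethoxy)‑2‑(trimethylsilyl)phenyl trifluoromethanesulfonate | COCOc1cc(OS(=O)(=O)C(F)(F)F)c([Si](C)(C)C)c(OCOC)c1 | intermediate
7 | acetovanillone (1‑(4‑hydroxy‑3‑methoxyphenyl)ethan‑1‑one) | CC(=O)c1ccc(O)c(OC)c1 | starting material
8 | 1‑[3‑methoxy‑4‑(methoxymethoxy)phenyl]ethan‑1‑one | CC(=O)c1ccc(OCOC)c(OC)c1 | intermediate
9 | methyl 3‑[3‑methoxy‑4‑(methoxymethoxy)phenyl]‑3‑oxopropanoate | COC(=O)CC(=O)c1ccc(OCOC)c(OC)c1 | intermediate
10 | methyl (3S)‑3‑hydroxy‑3‑[3‑methoxy‑4‑(methoxymethoxy)phenyl]propanoate | COC(=O)C[C@H](O)c1ccc(OCOC)c(OC)c1 | intermediate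
11 | methyl (3S)‑3‑[3‑methoxy‑4‑(methoxymethoxy)phenyl]‑3‑[(trimethylsilyl)oxy]propanoate | COC(=O)C[C@H](O[Si](C)(C)C)c1ccc(OCOC)c(OC)c1 | intermediate
12 | 3,5‑bis(methoxymethoxy)benzyne (1,2‑didehydro‑3,5‑bis(methoxymethoxy)benzene) | COCOC1=CC(OCOC)=CC#C1 | intermediate
13 | (2S)‑5,7‑bis(methoxymethoxy)‑2‑[3‑methoxy‑4‑(methoxymethoxy)phenyl]‑2,3‑dihydro‑4H‑chromen‑4‑one | COCOc1cc2c(c(OCOC)c1)C(=O)C[C@@H](c1ccc(OCOC)c(OC)c1)O2 | intermediate
14 | (2S)‑5‑hydroxy‑7‑(methoxymethoxy)‑2‑[3‑methoxy‑4‑(methoxymethoxy)phenyl]‑2,3‑dihydro‑4H‑chromen‑4‑one | COCOc1cc2c(c(O)c1)C(=O)C[C@@H](c1ccc(OCOC)c(OC)c1)O2 | intermediate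
15 | (2S)‑7‑(methoxymethoxy)‑2‑[3‑methoxy‑4‑(methoxymethoxy)phenyl]‑5‑[(3‑methylbut‑2‑en‑1‑yl)oxy]‑2,3‑dihydro‑4H‑chromen‑4‑one | COCOc1cc2c(c(OCC=C(C)C)c1)C(=O)C[C@@H](c1ccc(OCOC)c(OC)c1)O2 | intermediate
16 | (2S)‑7‑(methoxymethoxy)‑2‑[3‑methoxy‑4‑(methoxymethoxy)phenyl]‑6‑(2‑methylbut‑3‑en‑2‑yl)‑2,3‑dihydro‑4H‑chromene‑4,5(6H)‑dione (C6 epimers) | C=CC(C)(C)C1C(OCOC)=CC2=C(C1=O)C(=O)C[C@@H](c1ccc(OCOC)c(OC)c1)O2 | intermediate
17 | (2S)‑5‑hydroxy‑7‑(methoxymethoxy)‑2‑[3‑methoxy‑4‑(methoxymethoxy)phenyl]‑6‑(2‑methylbut‑3‑en‑2‑yl)‑2,3‑dihydro‑4H‑chromen‑4‑one | C=CC(C)(C)c1c(OCOC)cc2c(c1O)C(=O)C[C@@H](c1ccc(OCOC)c(OC)c1)O2 | intermediate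
18 | (2S)‑5,7‑dihydroxy‑2‑(4‑hydroxy‑3‑methoxyphenyl)‑6‑(2‑methylbut‑3‑en‑2‑yl)‑2,3‑dihydro‑4H‑chromen‑4‑one | C=CC(C)(C)c1c(O)cc2c(c1O)C(=O)C[C@@H](c1ccc(O)c(OC)c1)O2 | target

**Count and risks**

Total steps: 11. Longest linear sequence: 8 steps (steps 1–3 then 7–11, or steps 4–6 then 7–11).

Steps most likely to fail:

1. Step 7. The aryl anion may be quenched before it reaches the ester, either by adventitious protons or by proton transfer from C3, which leaves the open aryl ether or leads to elimination. Unmasking of the silyl ether may lag behind aryne formation, so the aryne is lost to fluoride or methoxide. Base‑induced opening of ring C may erode the C2 configuration. Fallback (known reactions, same two bonds made one after the other): β‑keto ester 9 is reduced with the enantiomeric catalyst RuCl(p‑cymene)[(R,R)‑TsDPEN] in HCO2H–Et3N to methyl (3R)‑3‑hydroxy‑3‑[3‑methoxy‑4‑(methoxymethoxy)phenyl]propanoate F1. Mitsunobu etherification of this alcohol with bromophenol 3 (PPh3, DIAD, toluene, 0 °C) should give, with inversion, methyl (3S)‑3‑[2‑bromo‑3,5‑bis(methoxymethoxy)phenoxy]‑3‑[3‑methoxy‑4‑(methoxymethoxy)phenyl]propanoate F2. Bromine–lithium exchange (n‑BuLi, THF, −100 °C) then closes ring C by Parham cyclisation onto the ester and returns to 13.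

2. Step 10. Over‑rearrangement is the danger: dienone 16 may undergo a Cope shift to C8 before it tautomerises, giving the 8‑prenyl isomer. Fallback (para position blocked): from 13, iodination (NIS, MeCN, 0 °C) at C8, the less hindered ring A position, should give (2S)‑8‑iodo‑5,7‑bis(methoxymethoxy)‑2‑[3‑methoxy‑4‑(methoxymethoxy)phenyl]‑2,3‑dihydro‑4H‑chromen‑4‑one F3. The operations of steps 8, 9 and 10 then lead through the 8‑iodo‑5‑hydroxy flavanone F4 and the 8‑iodo‑5‑O‑prenyl ether F5 to the 8‑iodo‑6‑(2‑methylbut‑3‑en‑2‑yl) phenol F6, in which C8 cannot accept the allyl unit. Reductive removal of iodine (Pd(OAc)2, PPh3, HCO2H, Et3N, DMF, 50 °C) returns to 17.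

3. Step 8. The three acetals may not be told apart well enough, so that the 7‑O and 4'‑O groups are lost along with the 5‑O group. Fallback (protect by difference in reactivity of the free phenols): from 13, all three acetals are removed (3 M HCl, MeOH, 45 °C) to give (2S)‑5,7‑dihydroxy‑2‑(4‑hydroxy‑3‑methoxyphenyl)‑2,3‑dihydro‑4H‑chromen‑4‑one F7. The two non‑chelated hydroxyls (7‑OH, 4'‑OH) are then re‑protected (MOMCl 2.1 equiv, i‑Pr2NEt, CH2Cl2, 0 °C), while the 5‑OH, hydrogen‑bonded to C4=O, should stay free; this returns to 14.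

**Further compounds**

F1 | step 7 | methyl (3R)‑3‑hydroxy‑3‑[3‑methoxy‑4‑(methoxymethoxy)phenyl]propanoate | COC(=O)C[C@@H](O)c1ccc(OCOC)c(OC)c1
F2 | step 7 | methyl (3S)‑3‑[2‑bromo‑3,5‑bis(methoxymethoxy)phenoxy]‑3‑[3‑methoxy‑4‑(methoxymethoxy)phenyl]propanoate | COC(=O)C[C@@H](c1ccc(OCOC)c(OC)c1)Oc1cc(OCOC)cc(OCOC)c1Br
F3 | step 10 | (2S)‑8‑iodo‑5,7‑bis(methoxymethoxy)‑2‑[3‑methoxy‑4‑(methoxymethoxy)phenyl]‑2,3‑dihydro‑4H‑chromen‑4‑one | COCOc1c(I)c2c(c(OCOC)c1)C(=O)C[C@@H](c1ccc(OCOC)c(OC)c1)O2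
F4 | step 10 | (2S)‑5‑hydroxy‑8‑iodo‑7‑(methoxymethoxy)‑2‑[3‑methoxy‑4‑(methoxymethoxy)phenyl]‑2,3‑dihydro‑4H‑chromen‑4‑one | COCOc1c(I)c2c(c(O)c1)C(=O)C[C@@H](c1ccc(OCOC)c(OC)c1)O2
F5 | step 10 | (2S)‑8‑iodo‑7‑(methoxymethoxy)‑2‑[3‑methoxy‑4‑(methoxymethoxy)phenyl]‑5‑[(3‑methylbut‑2‑en‑1‑yl)oxy]‑2,3‑dihydro‑4H‑chromen‑4‑one | COCOc1c(I)c2c(c(OCC=C(C)C)c1)C(=O)C[C@@H](c1ccc(OCOC)c(OC)c1)O2
F6 | step 10 | (2S)‑5‑hydroxy‑8‑iodo‑7‑(methoxymethoxy)‑2‑[3‑methoxy‑4‑(methoxymethoxy)phenyl]‑6‑(2‑methylbut‑3‑en‑2‑yl)‑2,3‑dihydro‑4H‑chromen‑4‑one | C=CC(C)(C)c1c(OCOC)c(I)c2c(c1O)C(=O)C[C@@H](c1ccc(OCOC)c(OC)c1)O2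
F7 | step 8 | (2S)‑5,7‑dihydroxy‑2‑(4‑hydroxy‑3‑methoxyphenyl)‑2,3‑dihydro‑4H‑chromen‑4‑one | Oc1cc2c(c(O)c1)C(=O)C[C@@H](c1ccc(O)c(OC)c1)O2
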